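**Assumption:** 2,3-O-isopropylidene-α-L-sorbofuranose (the mono-acetonide of L-sorbose) is taken as a purchasable starting material. Locants in steps 1–4 are sugar or hexenone numbers; in steps 5–6 they are those of the 7-oxabicyclo[4.1.0]heptene target (C1 bears CH2OBz).

**Retrosynthetic overview**
- The cyclohexene is closed last, by ring-closing metathesis (C4=C5) of a cis-disubstituted vinyl oxirane that carries a second vinyl group; the oxirane is therefore formed first and the carbocycle second.
- Key disconnection, oxirane bond C1–C6: the ketone carbon (C1) is joined to the C–Cl carbon of allyl chloride used with reversed polarity, as an α-chloroallyl carbanion equivalent delivered by a (Z)-γ-chloroallylborane. Two carbons that are both electrophilic in normal polarity are joined, and the resulting chlorohydrin closes to the epoxide.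
- The ketone, with C2(OMe) and C3(OBz) already in place, comes from L-sorbose: sugar C3 and C4 become target C2 and C3, and a zinc fragmentation of the 6-iodide unveils the ketone and the first vinyl group.

**Step 1**
Reactants: 1 2,3-O-isopropylidene-α-L-sorbofuranose
Product: 2 6-deoxy-6-iodo-2,3-O-isopropylidene-α-L-sorbofuranose
Conditions: I2, PPh3, imidazole, THF, 0 °C to rt
Reagents that add atoms: iodine, II
Why: Garegg–Samuelsson (Appel-type) iodination converts the unhindered primary 6-OH much faster than the neopentyl-like 1-OH beside the quaternary ketal carbon or the secondary 4-OH, and no stereocentre is touched.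

**Step 2**
Reactants: 2 6-deoxy-6-iodo-2,3-O-isopropylidene-α-L-sorbofuranose
Product: 3 1,4-di-O-benzoyl-6-deoxy-6-iodo-2,3-O-isopropylidene-α-L-sorbofuranose
Conditions: BzCl, pyridine, DMAP (cat.), CH2Cl2, 0 °C to rt
Reagents that add atoms: benzoyl chloride, O=C(Cl)c1ccccc1
Why: DMAP-catalysed acylation of the two remaining hydroxyls (O1, O4) installs both benzoates of the target in one operation; the acetonide and the alkyl iodide are inert.

**Step 3**
Reactants: 3 1,4-di-O-benzoyl-6-deoxy-6-iodo-2,3-O-isopropylidene-α-L-sorbofuranose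
Product: 5 (3S,4R)-3-hydroxy-2-oxohex-5-ene-1,4-diyl dibenzoate, via dioxolane hemiketal 4 (not isolated)
Conditions: Zn dust (activated), THF/H2O 4:1, ultrasound, 40 °C; crude product used at once
Reagents that add atoms: none
Why: Bernet–Vasella reductive fragmentation: zinc inserts into the C6–I bond, β-elimination opens the furanose (C5=C6 formed, ring oxygen expelled onto C2), and hemiketal 4 sheds acetone to unveil the C2 ketone and the free 3-OH; C3 and C4 are untouched, and the neutral medium with immediate use limits benzoyl migration or epimerisation of the α-ketol.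

**Step 4**
Reactants: 5 (3S,4R)-3-hydroxy-2-oxohex-5-ene-1,4-diyl dibenzoate
Product: 6 (3S,4R)-3-methoxy-2-oxohex-5-ene-1,4-diyl dibenzoate
Conditions: Me3OBF4, 1,8-bis(dimethylamino)naphthalene, 4 Å sieves, CH2Cl2, 0 °C to rt
Reagents that add atoms: trimethyloxonium tetrafluoroborate, C[O+](C)C.F[B-](F)(F)F
Why: Meerwein-salt O-methylation buffered by a hindered non-nucleophilic base alkylates the only free hydroxyl without enolising the ketone, eliminating the β-benzoate or inducing acyl migration, so the C3 stereocentre is kept.

**Step 5 (key step)**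
Reactants: 6 (3S,4R)-3-methoxy-2-oxohex-5-ene-1,4-diyl dibenzoate; 7 allyl chloride
Product: 11 [(2R,3R)-2-[(1S,2R)-2-(benzoyloxy)-1-methoxybut-3-en-1-yl]-3-vinyloxiran-2-yl]methyl benzoate, via chloroallylborane 8 (not isolated), via borinate 9 (not isolated), via chlorohydrin 10 (not isolated)
Conditions: 7, LiN(C6H11)2, (+)-Ipc2BOMe (from (−)-α-pinene), Et2O, −95 °C; BF3·OEt2; then 6, −95 to −78 °C; HOCH2CH2NH2, rt; then DBU, CH2Cl2, rt
Reagents that add atoms: allyl chloride (compound 7), C=CCCl
Why: Proposed new method: deprotonation of 7 turns its C–Cl carbon, normally an electrophile, into the nucleophilic terminus of (Z)-γ-chloroallylborane 8 (an α-chloroallyl anion, i.e. a 1-oxyallyl d1 equivalent at the epoxide oxidation level), which joins it to the equally electrophilic ketone carbon of 6 through a closed chair transition state; the closest known reactions are the Oehlschlager–Brown γ-chloroallylboration of aldehydes to syn-chlorohydrins and cis-vinyl oxiranes and the allylboration of ketones by B-allyldialkylboranes, and the ketone here is activated by two α-oxygen substituents; with the branched C3 arm equatorial and CH2OBz axial the Z reagent gives the syn chlorohydrin, attack occurs anti to the C3–OMe bond (Cornforth/Felkin–Anh, non-chelating boron) on the face I expect the (−)-α-pinene-derived Ipc2B group to prefer (matched, by Brown's facial rule as I recall it), which sets C1 of the target, and DBU closes the oxirane by SN2 with inversion at the chlorinated carbon, which sets C6 and places the vinyl group cis to the C2 chain.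

**Step 6**
Reactants: 11 [(2R,3R)-2-[(1S,2R)-2-(benzoyloxy)-1-methoxybut-3-en-1-yl]-3-vinyloxiran-2-yl]methyl benzoate
Product: 12 [(1R,2S,3R,6R)-3-(benzoyloxy)-2-methoxy-7-oxabicyclo[4.1.0]hept-4-en-1-yl]methyl benzoate
Conditions: second-generation Grubbs catalyst RuCl2(=CHPh)(PCy3)(H2IMes) (5 mol %), CH2Cl2, 40 °C
Reagents that add atoms: none
Why: Ring-closing olefin metathesis of the two terminal vinyl groups, held close by the cis-oxirane, releases ethylene and forms the cyclohexene (C4=C5) without touching any stereocentre; benzoates, methyl ether and the trisubstituted epoxide tolerate the ruthenium carbene.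

**Compound list**
1 | 2,3-O-isopropylidene-α-L-sorbofuranose | OC[C@@]12O[C@@H](CO)[C@@H](O)[C@@H]1OC(C)(C)O2 | starting material
2 | 6-deoxy-6-iodo-2,3-O-isopropylidene-α-L-sorbofuranose | OC[C@@]12O[C@@H](CI)[C@@H](O)[C@@H]1OC(C)(C)O2 | intermediate
3 | 1,4-di-O-benzoyl-6-deoxy-6-iodo-2,3-O-isopropylidene-α-L-sorbofuranose | O=C(c1ccccc1)OC[C@@]23O[C@@H](CI)[C@@H](OC(=O)c4ccccc4)[C@@H]2OC(C)(C)O3 | intermediate
4 | dioxolane hemiketal: 4-(benzoyloxymethyl)-5-[(1R)-1-(benzoyloxy)allyl]-2,2-dimethyl-1,3-dioxolan-4-ol (present as its zinc alkoxide; sugar configurations retained) | O=C(c1ccccc1)OC[C@]2(O)OC(C)(C)O[C@H]2[C@H](OC(=O)c3ccccc3)C=C | intermediate (not isolated)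
5 | (3S,4R)-3-hydroxy-2-oxohex-5-ene-1,4-diyl dibenzoate | O=C(c1ccccc1)OCC(=O)[C@@H](O)[C@H](OC(=O)c2ccccc2)C=C | intermediate
6 | (3S,4R)-3-methoxy-2-oxohex-5-ene-1,4-diyl dibenzoate | O=C(c1ccccc1)OCC(=O)[C@@H](OC)[C@H](OC(=O)c2ccccc2)C=C | intermediate
7 | allyl chloride | C=CCCl | starting material
8 | (Z)-(3-chloroallyl)diisopinocampheylborane, Ipc groups from (−)-α-pinene | Cl/C=C\CB([C@H]1C[C@H]2C[C@@H]([C@@H]1C)C2(C)C)[C@H]3C[C@H]4C[C@@H]([C@@H]3C)C4(C)C | intermediate (not isolated)
9 | diisopinocampheylborinate ester of chlorohydrin 10 (B on the tertiary oxygen) | CO[C@@H]([C@H](OC(=O)c1ccccc1)C=C)[C@@](OB([C@H]2C[C@H]3C[C@@H]([C@@H]2C)C3(C)C)[C@H]4C[C@H]5C[C@@H]([C@@H]4C)C5(C)C)(COC(=O)c6ccccc6)[C@@H](Cl)C=C | intermediate (not isolated)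
10 | (3R,4S,5S,6S)-5-[(benzoyloxy)methyl]-6-chloro-5-hydroxy-4-methoxyocta-1,7-dien-3-yl benzoate (syn chlorohydrin) | CO[C@@H]([C@H](OC(=O)c1ccccc1)C=C)[C@@](O)(COC(=O)c2ccccc2)[C@@H](Cl)C=C | intermediate (not isolated)
11 | [(2R,3R)-2-[(1S,2R)-2-(benzoyloxy)-1-methoxybut-3-en-1-yl]-3-vinyloxiran-2-yl]methyl benzoate | CO[C@@H]([C@H](OC(=O)c1ccccc1)C=C)[C@]1(COC(=O)c2ccccc2)O[C@@H]1C=C | intermediate
12 | [(1R,2S,3R,6R)-3-(benzoyloxy)-2-methoxy-7-oxabicyclo[4.1.0]hept-4-en-1-yl]methyl benzoate | CO[C@H]1[C@H](OC(=O)c2ccccc2)C=C[C@H]2O[C@]21COC(=O)c1ccccc1 | target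

**Total step count:** 6. **Longest linear sequence:** 6 steps (1 to 12).

**Steps most likely to fail, with fallbacks**

Step 5 (most at risk). The γ-chloroallylboration is established for aldehydes, not ketones; the hindered ketone may react too slowly at −95 to −78 °C, or the equatorial/axial preference may be weak. The anti chlorohydrin would give a trans-oxirane that cannot ring-close and would be lost at step 6. The fallback sets out from 6 and makes the same bond under Lewis-acid activation. BF3·OEt2-promoted addition of (Z)-tributyl[3-(tert-butyldimethylsilyloxy)allyl]stannane in CH2Cl2 at −78 °C (an α-silyloxyallyl anion equivalent; open, non-chelated transition state, same facial control, syn adduct) gives the tertiary alcohol silyl ether F1. HF·pyridine then frees the allylic hydroxyl to give the diol F2. MsCl/Et3N at −20 °C sulfonylates only the secondary hydroxyl to give the mesylate F3, and DBU closes the oxirane with inversion, coming back to the route at 11.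

Step 4. The α-ketol 5 may suffer benzoyl migration from O4 to O3, epimerisation or β-elimination before or during methylation. The fallback sets out from 3 and installs the methyl ether while the furanose ring still holds O3 and O4 trans, where acyl migration is geometrically disfavoured. HCl in MeOH (from AcCl) exchanges the acetonide for the methyl ketoside with a free 3-OH, the methyl furanoside F4 (anomer mixture; both anomers serve). MeOTf with 2,6-di-tert-butyl-4-methylpyridine gives the 3-O-methyl ether F5. Zinc fragmentation of F5 under the step 3 conditions then delivers the ketone directly, coming back to the route at 6 and bypassing 5.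

Step 6. The vinyl oxirane next to the ruthenium carbene may open or isomerise, and both alkenes are deactivated by allylic oxygen. The fallback sets out from chlorohydrin 10, isolated after the 2-aminoethanol work-up of step 5. Ring-closing metathesis with the same catalyst gives the cyclic trans-chlorohydrin F6, and DBU then forms the epoxide on the ring, coming back to the route at 12.

**Further compounds**
F1 | step 5 | tert-butyldimethylsilyl ether analogue of 10 (OSiMe2tBu in place of Cl, same spatial arrangement at all four centres) | CO[C@@H]([C@H](OC(=O)c1ccccc1)C=C)[C@@](O)(COC(=O)c2ccccc2)[C@@H](O[Si](C)(C)C(C)(C)C)C=C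
F2 | step 5 | syn diol analogue of 10 (OH in place of Cl, same spatial arrangement) | CO[C@@H]([C@H](OC(=O)c1ccccc1)C=C)[C@@](O)(COC(=O)c2ccccc2)[C@@H](O)C=C
F3 | step 5 | secondary methanesulfonate of F2 (OMs in place of Cl of 10, same spatial arrangement) | CO[C@@H]([C@H](OC(=O)c1ccccc1)C=C)[C@@](O)(COC(=O)c2ccccc2)[C@@H](OS(C)(=O)=O)C=C
F4 | step 4 | methyl 1,4-di-O-benzoyl-6-deoxy-6-iodo-α-L-sorbofuranoside (α-anomer drawn) | O=C(c1ccccc1)OC[C@@]2(OC)O[C@@H](CI)[C@@H](OC(=O)c3ccccc3)[C@@H]2O
F5 | step 4 | methyl 1,4-di-O-benzoyl-6-deoxy-6-iodo-3-O-methyl-α-L-sorbofuranoside (α-anomer drawn) | O=C(c1ccccc1)OC[C@@]2(OC)O[C@@H](CI)[C@@H](OC(=O)c3ccccc3)[C@@H]2OC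
F6 | step 6 | [(1S,2S,3R,6S)-3-(benzoyloxy)-6-chloro-1-hydroxy-2-methoxycyclohex-4-en-1-yl]methyl benzoate (Cl trans to the tertiary OH) | CO[C@H]1[C@H](OC(=O)c2ccccc2)C=C[C@H](Cl)[C@]1(O)COC(=O)c1ccccc1
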